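The pyran ring is disconnected at C3–C4 by re-inserting a nitrogen atom: the chroman is the product of nitrogen deletion from a (3R)-3-aryl-2,3,4,5-tetrahydro-1,4-benzoxazepine. The key step exploits that C3 is benzylic to ring B and C4 is benzylic to ring A, so N2 loss from the derived 1,1-diazene leaves a tethered, doubly benzylic radical pair that collapses to the C3–C4 bond. This contracts the seven-membered O1/C2/C3/N/C4/C4a/C8a ring to the six-membered pyran with C3 unchanged. The nitrogen is a traceless linchpin: it sets C3 (N-sulfinyl ketimine reduction) and brings in C4 (Pictet–Spengler with formaldehyde para to the C7 hydroxyl).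

Key step: step 9

Assumption: hydride addition to the N-sulfinyl ketimine is taken to follow the usual cyclic model for aryl alkyl ketimines (aryl as the large group); if the aryloxymethyl group reversed the sense, (R)-tert-butanesulfinamide would be used instead.

Step 1
Reactants: 1 2-iodobenzene-1,3-diol; 2 2-methylbut-3-en-2-ol
Product: 4 2-(3-hydroxy-3-methylbutyl)benzene-1,3-diol, via B-alkyl-9-BBN adduct 3 (not isolated)
Conditions: 2, 9-BBN, THF, 0 °C to rt; then 1, Pd(dppf)Cl2 (cat.), 3 M aq NaOH, 65 °C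
Reagents that add atoms: none
Why: 9-BBN adds anti-Markovnikov to the terminal alkene and the B-alkyl borane then undergoes B-alkyl Suzuki–Miyaura coupling with the aryl iodide, hydroxide forming the borate and carrying the phenols as phenoxides.

Step 2
Reactants: 5 1-(2,4-dihydroxyphenyl)ethanone
Product: 6 1-[2-hydroxy-4-(3-methylbut-2-enyloxy)phenyl]ethanone
Conditions: prenyl bromide, K2CO3, acetone, reflux
Reagents that add atoms: prenyl bromide (1-bromo-3-methylbut-2-ene), CC(C)=CCBr
Why: Williamson etherification should be selective for the 4-OH because the 2-OH is held in a hydrogen bond to the acetyl carbonyl.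

Step 3
Reactants: 6 1-[2-hydroxy-4-(3-methylbut-2-enyloxy)phenyl]ethanone
Product: 7 triisopropyl({1-[4-(3-methylbut-2-enyloxy)-2-(triisopropylsilyloxy)phenyl]ethenyl}oxy)silane
Conditions: TIPSOTf (2.3 equiv), Et3N, CH2Cl2, 0 °C to rt
Reagents that add atoms: triisopropylsilyl trifluoromethanesulfonate, CC(C)[Si](C(C)C)(C(C)C)OS(=O)(=O)C(F)(F)F
Why: The silyl triflate with amine base should silylate the chelated phenol and convert the methyl ketone into its silyl enol ether in one operation (soft enolisation).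

Step 4
Reactants: 7 triisopropyl({1-[4-(3-methylbut-2-enyloxy)-2-(triisopropylsilyloxy)phenyl]ethenyl}oxy)silane
Product: 8 2-bromo-1-[4-(3-methylbut-2-enyloxy)-2-(triisopropylsilyloxy)phenyl]ethanone
Conditions: NBS, THF, −78 °C; aqueous work-up
Reagents that add atoms: N-bromosuccinimide, O=C1CCC(=O)N1Br
Why: Electrophilic bromination of the silyl enol ether at low temperature should be far faster than attack on the trisubstituted alkene or the arene and gives the α-bromo ketone regiospecifically.

Step 5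
Reactants: 4 2-(3-hydroxy-3-methylbutyl)benzene-1,3-diol (3 equiv); 8 2-bromo-1-[4-(3-methylbut-2-enyloxy)-2-(triisopropylsilyloxy)phenyl]ethanone
Product: 9 2-[3-hydroxy-2-(3-hydroxy-3-methylbutyl)phenoxy]-1-[4-(3-methylbut-2-enyloxy)-2-(triisopropylsilyloxy)phenyl]ethanone
Conditions: K2CO3, acetone, rt; excess 4 recovered
Reagents that add atoms: none
Why: Williamson etherification of the symmetric resorcinol, in which both phenols are equivalent, the excess of 4 limits double alkylation and the tertiary alcohol does not compete.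

Step 6
Reactants: 9 2-[3-hydroxy-2-(3-hydroxy-3-methylbutyl)phenoxy]-1-[4-(3-methylbut-2-enyloxy)-2-(triisopropylsilyloxy)phenyl]ethanone
Product: 10 2-[3-hydroxy-2-(3-hydroxy-3-methylbutyl)phenoxy]-1-[4-hydroxy-5-(2-methylbut-3-en-2-yl)-2-(triisopropylsilyloxy)phenyl]ethanone
Conditions: EtOH/H2O (4:1), 130 °C, sealed tube
Reagents that add atoms: none
Why: Aromatic Claisen rearrangement ([3,3]) of the aryl prenyl ether should deliver the 1,1-dimethylallyl group to C5′ because C3′ is shielded by the ortho silyloxy group, with the para-acyl group and the aqueous medium accelerating the shift as in related para-acyl aryl prenyl ethers.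

Step 7
Reactants: 10 2-[3-hydroxy-2-(3-hydroxy-3-methylbutyl)phenoxy]-1-[4-hydroxy-5-(2-methylbut-3-en-2-yl)-2-(triisopropylsilyloxy)phenyl]ethanone
Product: 12 (S)-N-{(1R)-2-[3-hydroxy-2-(3-hydroxy-3-methylbutyl)phenoxy]-1-[4-hydroxy-5-(2-methylbut-3-en-2-yl)-2-(triisopropylsilyloxy)phenyl]ethyl}-2-methylpropane-2-sulfinamide, via N-sulfinyl ketimine 11 (not isolated)
Conditions: (S)-tert-butanesulfinamide, Ti(OEt)4, THF, 65 °C; then NaBH4, −48 °C
Reagents that add atoms: (S)-2-methylpropane-2-sulfinamide, CC(C)(C)[S@](=O)N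
Why: Ti(OEt)4-mediated condensation gives ketimine 11 and borohydride is delivered through the cyclic sulfinyl-oxygen-bound transition state to the face that should set the C–N stereocentre as R (tert-butanesulfinamide ketimine reduction; any minor diastereomer is removed by chromatography).

Step 8
Reactants: 12 (S)-N-{(1R)-2-[3-hydroxy-2-(3-hydroxy-3-methylbutyl)phenoxy]-1-[4-hydroxy-5-(2-methylbut-3-en-2-yl)-2-(triisopropylsilyloxy)phenyl]ethyl}-2-methylpropane-2-sulfinamide
Product: 14 (3R)-3-[4-hydroxy-5-(2-methylbut-3-en-2-yl)-2-(triisopropylsilyloxy)phenyl]-9-(3-hydroxy-3-methylbutyl)-2,3,4,5-tetrahydro-1,4-benzoxazepin-8-ol, via primary amine 13 (not isolated)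
Conditions: HCl (4 M in dioxane), MeOH, 0 °C; NaHCO3; then 37% aq CH2O (1.05 equiv), MeOH, 50 °C
Reagents that add atoms: formaldehyde, C=O
Why: Methanolic HCl cleaves the N–S bond and the freed amine condenses with formaldehyde to an iminium ion that should be trapped by the arene carbon ortho to the ether oxygen and para to the free phenol, the only position the tether can reach (phenolic Pictet–Spengler/Mannich cyclisation, 7-endo).

Step 9
Reactants: 14 (3R)-3-[4-hydroxy-5-(2-methylbut-3-en-2-yl)-2-(triisopropylsilyloxy)phenyl]-9-(3-hydroxy-3-methylbutyl)-2,3,4,5-tetrahydro-1,4-benzoxazepin-8-ol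
Product: 16 (3R)-3-[4-hydroxy-5-(2-methylbut-3-en-2-yl)-2-(triisopropylsilyloxy)phenyl]-8-(3-hydroxy-3-methylbutyl)chroman-7-ol, via 1,1-diazene 15 (not isolated)
Conditions: N-(benzyloxy)-N-(pivaloyloxy)-4-(trifluoromethyl)benzamide (1.5 equiv), THF, 45 °C
Reagents that add atoms: none
Why: The secondary amine attacks the anomeric amide at nitrogen with loss of pivalate, the N–N adduct expels benzyl 4-(trifluoromethyl)benzoate to give 1,1-diazene 15, and loss of N2 leaves a singlet C3/C4 radical pair, both centres benzylic, that recombines within the O1–C2/arene tether. The closest known reaction type is the nitrogen-deletion ring contraction of cyclic α-aryl secondary amines (pyrrolidines to cyclobutanes, tetrahydroisoquinolines to indanes) and the older oxidation of cyclic N-amino-2-arylamines. The pyran ring closes by radical–radical recombination forming C3–C4, a 7→6 contraction in which the ring nitrogen is the only atom lost. No new stereocentre forms; C3 is expected to keep its configuration because bond formation from the tethered pair should be faster than rotation about C2–C3, so C–N is replaced by C–C with retention to give 3R. The step needs N-amination only at nitrogen and recombination in preference to β-scission or hydrogen transfer, which the single basic amine, the double benzylic stabilisation and the short tether should secure.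

Step 10
Reactants: 16 (3R)-3-[4-hydroxy-5-(2-methylbut-3-en-2-yl)-2-(triisopropylsilyloxy)phenyl]-8-(3-hydroxy-3-methylbutyl)chroman-7-ol
Product: 17 (3R)-3-[2,4-dihydroxy-5-(2-methylbut-3-en-2-yl)phenyl]-8-(3-hydroxy-3-methylbutyl)chroman-7-ol (CNP0420388.1)
Conditions: TBAF, AcOH, THF, 0 °C
Reagents that add atoms: none
Why: Buffered fluoride cleaves the aryl silyl ether under non-acidic conditions that should leave the tertiary alcohol, the terminal alkene and C3 untouched (fluoride desilylation).

Compound list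
1 | 2-iodobenzene-1,3-diol | Oc1cccc(O)c1I | starting material
2 | 2-methylbut-3-en-2-ol | CC(C)(O)C=C | starting material
3 | 4-(9-borabicyclo[3.3.1]nonan-9-yl)-2-methylbutan-2-ol | CC(C)(O)CCB1C2CCCC1CCC2 | intermediate
4 | 2-(3-hydroxy-3-methylbutyl)benzene-1,3-diol | CC(C)(O)CCc1c(O)cccc1O | intermediate
5 | 1-(2,4-dihydroxyphenyl)ethanone | CC(=O)c1ccc(O)cc1O | starting material
6 | 1-[2-hydroxy-4-(3-methylbut-2-enyloxy)phenyl]ethanone | CC(=O)c1ccc(OCC=C(C)C)cc1O | intermediate
7 | triisopropyl({1-[4-(3-methylbut-2-enyloxy)-2-(triisopropylsilyloxy)phenyl]ethenyl}oxy)silane | C=C(O[Si](C(C)C)(C(C)C)C(C)C)c1ccc(OCC=C(C)C)cc1O[Si](C(C)C)(C(C)C)C(C)C | intermediate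
8 | 2-bromo-1-[4-(3-methylbut-2-enyloxy)-2-(triisopropylsilyloxy)phenyl]ethanone | O=C(CBr)c1ccc(OCC=C(C)C)cc1O[Si](C(C)C)(C(C)C)C(C)C | intermediate
9 | 2-[3-hydroxy-2-(3-hydroxy-3-methylbutyl)phenoxy]-1-[4-(3-methylbut-2-enyloxy)-2-(triisopropylsilyloxy)phenyl]ethanone | CC(C)(O)CCc1c(O)cccc1OCC(=O)c1ccc(OCC=C(C)C)cc1O[Si](C(C)C)(C(C)C)C(C)C | intermediate
10 | 2-[3-hydroxy-2-(3-hydroxy-3-methylbutyl)phenoxy]-1-[4-hydroxy-5-(2-methylbut-3-en-2-yl)-2-(triisopropylsilyloxy)phenyl]ethanone | CC(C)(O)CCc1c(O)cccc1OCC(=O)c1cc(C(C)(C)C=C)c(O)cc1O[Si](C(C)C)(C(C)C)C(C)C | intermediate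
11 | (S at sulfur, Z)-N-sulfinyl ketimine of 10 with (S)-tert-butanesulfinamide, sulfinyl group syn to the aryloxymethyl group | CC(C)(C)[S@](=O)/N=C(\COc1cccc(O)c1CCC(C)(C)O)c1cc(C(C)(C)C=C)c(O)cc1O[Si](C(C)C)(C(C)C)C(C)C | intermediate
12 | (S)-N-{(1R)-2-[3-hydroxy-2-(3-hydroxy-3-methylbutyl)phenoxy]-1-[4-hydroxy-5-(2-methylbut-3-en-2-yl)-2-(triisopropylsilyloxy)phenyl]ethyl}-2-methylpropane-2-sulfinamide | CC(C)(C)[S@](=O)N[C@@H](COc1cccc(O)c1CCC(C)(C)O)c1cc(C(C)(C)C=C)c(O)cc1O[Si](C(C)C)(C(C)C)C(C)C | intermediate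
13 | 3-{(2R)-2-amino-2-[4-hydroxy-5-(2-methylbut-3-en-2-yl)-2-(triisopropylsilyloxy)phenyl]ethoxy}-2-(3-hydroxy-3-methylbutyl)phenol | N[C@@H](COc1cccc(O)c1CCC(C)(C)O)c1cc(C(C)(C)C=C)c(O)cc1O[Si](C(C)C)(C(C)C)C(C)C | intermediate
14 | (3R)-3-[4-hydroxy-5-(2-methylbut-3-en-2-yl)-2-(triisopropylsilyloxy)phenyl]-9-(3-hydroxy-3-methylbutyl)-2,3,4,5-tetrahydro-1,4-benzoxazepin-8-ol | CC(C)(O)CCc1c(O)ccc2CN[C@@H](COc12)c1cc(C(C)(C)C=C)c(O)cc1O[Si](C(C)C)(C(C)C)C(C)C | intermediate
15 | 1,1-diazene of 14 (ring N4 carrying an exocyclic =N−, 3R) | CC(C)(O)CCc1c(O)ccc2C[N+](=[N-])[C@@H](COc12)c1cc(C(C)(C)C=C)c(O)cc1O[Si](C(C)C)(C(C)C)C(C)C | intermediate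
16 | (3R)-3-[4-hydroxy-5-(2-methylbut-3-en-2-yl)-2-(triisopropylsilyloxy)phenyl]-8-(3-hydroxy-3-methylbutyl)chroman-7-ol | CC(C)(O)CCc1c(O)ccc2C[C@@H](COc12)c1cc(C(C)(C)C=C)c(O)cc1O[Si](C(C)C)(C(C)C)C(C)C | intermediate
17 | (3R)-3-[2,4-dihydroxy-5-(2-methylbut-3-en-2-yl)phenyl]-8-(3-hydroxy-3-methylbutyl)chroman-7-ol (CNP0420388.1) | CC(C)(O)CCc1c(O)ccc2C[C@@H](COc12)c1cc(C(C)(C)C=C)c(O)cc1O | target

Total step count: 10. Longest linear sequence: 9 steps (steps 2 to 10, from 5); step 1 is a one-step branch that joins at step 5.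

Steps most likely to fail

Step 9 (nitrogen deletion). The radical pair may live long enough for rotation about C2–C3, which would erode the configuration at C3. It may also transfer hydrogen from C2 or undergo β-scission of the aryloxy group, which would open the ring instead of contracting it. The anomeric amide may in addition be consumed at the phenols. The fallback sets out from 14 and separates amination from nitrogen loss. N-amination with hydroxylamine-O-sulfonic acid and K2CO3 in aqueous THF should give the hydrazine (3R)-4-amino-3-[4-hydroxy-5-(2-methylbut-3-en-2-yl)-2-(triisopropylsilyloxy)phenyl]-9-(3-hydroxy-3-methylbutyl)-2,3,4,5-tetrahydro-1,4-benzoxazepin-8-ol F1. This isolable compound is then oxidised with yellow HgO in EtOH at 0 °C (classical hydrazine oxidation to the 1,1-diazene). N2 is then lost well below room temperature, where collapse of the tethered pair should be most faithful, and the route is rejoined at 16.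

Step 8 (Pictet–Spengler). The 7-endo attack of the arene may be slower than intermolecular aminomethylation of the phenol rings or N,N-acetal formation, giving oligomers. The fallback sets out from 12 and changes the electrophile from an iminium to an N-sulfonyliminium ion. After acidolysis to 13, NsCl with NaHCO3 in CH2Cl2/H2O should give N-{(1R)-2-[3-hydroxy-2-(3-hydroxy-3-methylbutyl)phenoxy]-1-[4-hydroxy-5-(2-methylbut-3-en-2-yl)-2-(triisopropylsilyloxy)phenyl]ethyl}-2-nitrobenzenesulfonamide F2. Paraformaldehyde with catalytic camphorsulfonic acid in CH2Cl2 should cyclise it to (3R)-3-[4-hydroxy-5-(2-methylbut-3-en-2-yl)-2-(triisopropylsilyloxy)phenyl]-9-(3-hydroxy-3-methylbutyl)-4-(2-nitrophenylsulfonyl)-2,3,4,5-tetrahydro-1,4-benzoxazepin-8-ol F3. No basic nitrogen remains in F3, so a second Mannich reaction is excluded. Thiophenol with K2CO3 in MeCN removes the sulfonyl group and returns 14.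

Step 1 (B-alkyl Suzuki coupling). Oxidative addition into the doubly ortho-oxygenated, phenoxide-rich aryl iodide may be slower than protodeiodination or decomposition of the alkylborane. The fallback sets out from 1 and makes the C–C bond by polar chemistry. MOMCl with iPr2NEt should give 2-iodo-1,3-bis(methoxymethoxy)benzene F4. Iodine–lithium exchange (n-BuLi, THF, −78 °C) followed by BF3·OEt2-promoted opening of 2,2-dimethyloxetane at its CH2 terminus should give 4-[2,6-bis(methoxymethoxy)phenyl]-2-methylbutan-2-ol F5. ZnBr2 with n-PrSH in CH2Cl2 at 0 °C removes the acetals without ionising the tertiary alcohol and returns 4.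

Further compounds
F1 | step 9 | (3R)-4-amino-3-[4-hydroxy-5-(2-methylbut-3-en-2-yl)-2-(triisopropylsilyloxy)phenyl]-9-(3-hydroxy-3-methylbutyl)-2,3,4,5-tetrahydro-1,4-benzoxazepin-8-ol | CC(C)(O)CCc1c(O)ccc2CN(N)[C@@H](COc12)c1cc(C(C)(C)C=C)c(O)cc1O[Si](C(C)C)(C(C)C)C(C)C
F2 | step 8 | N-{(1R)-2-[3-hydroxy-2-(3-hydroxy-3-methylbutyl)phenoxy]-1-[4-hydroxy-5-(2-methylbut-3-en-2-yl)-2-(triisopropylsilyloxy)phenyl]ethyl}-2-nitrobenzenesulfonamide | [O-][N+](=O)c1ccccc1S(=O)(=O)N[C@@H](COc1cccc(O)c1CCC(C)(C)O)c1cc(C(C)(C)C=C)c(O)cc1O[Si](C(C)C)(C(C)C)C(C)C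
F3 | step 8 | (3R)-3-[4-hydroxy-5-(2-methylbut-3-en-2-yl)-2-(triisopropylsilyloxy)phenyl]-9-(3-hydroxy-3-methylbutyl)-4-(2-nitrophenylsulfonyl)-2,3,4,5-tetrahydro-1,4-benzoxazepin-8-ol | CC(C)(O)CCc1c(O)ccc2CN([C@@H](COc12)c1cc(C(C)(C)C=C)c(O)cc1O[Si](C(C)C)(C(C)C)C(C)C)S(=O)(=O)c1ccccc1[N+](=O)[O-]
F4 | step 1 | 2-iodo-1,3-bis(methoxymethoxy)benzene | COCOc1cccc(OCOC)c1I
F5 | step 1 | 4-[2,6-bis(methoxymethoxy)phenyl]-2-methylbutan-2-ol | COCOc1cccc(OCOC)c1CCC(C)(C)O
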